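In a one-step world that runs to its end, the starting material you charge ends as target, whatever the charge. The two earlier runs show something else.

| flask | starting material | second substrate | solid reagent | remark | time |
|---|---|---|---|---|---|
| north-east | 0.010 M | 1 equiv | 3 equiv | run made earlier |  |
| south-east | 0.040 M | 1 equiv | 3 equiv | run made earlier |  |
| flask | 0.020 M | 1.00 equiv | 3.00 equiv |  | 1.0 h |

| run | time / min | target / % | starting material / % |
|---|---|---|---|
| north-east | 3.00 | 17.6 | 0 |
| north-east | 10.0 | 18.0 | 0 |
| north-east | 15.0 | 17.5 | 1.3 |
| north-east | 25.0 | 18.9 | 0 |
| north-east | 40.0 | 17.0 | 0.1 |
| south-east | 8.00 | 4.0 | 1.9 |
| south-east | 15.0 | 5.9 | 0 |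
| south-east | 20.0 | 5.8 | 0 |
| south-east | 30.0 | 4.6 | 1.1 |
| south-east | 40.0 | 4.0 | 0.1 |

(scatter of a reading: 1 percentage point)

- solid reagent is a solid; its amount is given per volume of the solution
- at the start none of the solid reagent is in solution
- the reaction counts as stopped when no species that holds the starting material changes by six tenths of a point or more over the second half of the time

- why nothing more happens at 1.0 h, or that something still does (for what has run out or reacted, a solid counts together with what of it has only dissolved) (all of the starting material has reacted / it is still moving / the partner has run out first)
- how much target there is at 1.0 h, in percent of the starting material charged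

In both runs starting material never reads above 1.9%, against a scatter of 1 percentage point, and target stays flat within that scatter, so time drops out. As a percentage, the plateau falls from 17.8% to 4.86%. As a concentration it barely moves: 1.78 mM against 1.94 mM, while the charge rose from 0.010 M to 0.040 M.

So freeze that. The target level, the mean plateau concentration read at these equivalents, is 1.86 mM, and at these equivalents I take the yield as that level divided by the charge. The flask has the same equivalents at 0.020 M, so I reckon 9.30%, with the starting material reacted and the target flat at 1.0 h.

The forecast also says all of the starting material has reacted, with 9.3% (range 8% to 11%), holding that “nearly the same amount of target forms whatever the loading”. The flask gives: all of the starting material has reacted, with 9.48% of target.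

    starting material + partner → target (k = 1.50 M⁻¹ s⁻¹)
    second substrate + partner → second product (k = 1.60 M⁻¹ s⁻¹)
    starting material + second substrate → cross product (k = 2.70 M⁻¹ s⁻¹)
    starting material + target → side product (k = 9.70 M⁻¹ s⁻¹)
    solid reagent ⇌ partner, rate k5*(cs5 - [partner]) while solid is left; crystals form when [partner] > cs5 (solubility = 16.0 mM, k = 0.0920 s⁻¹)

At 0.00501 h the flask spends starting material 1.5 times as fast on cross product as on target, and it makes target 1.50 times as fast as it uses it up. At 1.0 h the flask's target stands at 1.90 mM, against the level of 1.86 mM read from the runs. The level belongs to these equivalents: a neighbour flask, like this one but with 2.50 equiv of second substrate, ends at 4.74% of target, or 0.948 mM, half that level, with 89.0% as cross product.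

The earlier runs and the new flask were computed with constants of no real substance, and the scatter is random.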